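The route rests on cutting lactone D and ring C together. Lactone D is a γ-lactone whose oxygen-bearing γ-carbon (Cf) is the quaternary carbon shared by rings B, C and D, and whose β-carbon (Cg) is the adjacent ring C methine. That pattern is what a ketone C=O, an alkyne and CO leave behind. A Mo(CO)6-mediated hetero-Pauson–Khand reaction therefore turns an acyclic 1,7-ynone in one operation into the ring C/ring D butenolide and creates the quaternary centre. The precursor is a terminal propargylic silyl ether carrying the ethyl centre, a dioxolane-masked neighbouring carbonyl, the reacting ketone and the lactone E side chain with a silyloxy handle for nitrogen.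

Key step: step 16

Remarks on the chemistry (assumptions, one line each):
- Atom labels (target): ring C = Ca(Et)–Cb–Cc–Cf–Cg–Ch(OH); ring B = N–Cd–Ce–Cf–Cc; ring A = N–(CH2)4–Cb=Cc; ring D = Cf–O–C(=O)–CH(Me)–Cg; lactone E hangs on Cd.
- The propargylic oxygen is carried as a TIPS ether, which resists silyl migration to carbanions and is acid-stable enough for the late ketal hydrolysis.
- The Cd carbinol is a spectator in the key step. A Felkin-type aldol is expected to give its (R)-epimer, whereas azide displacement with inversion needs (S), so the centre is re-set after the key step (steps 21 and 22).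
- The four-carbon bridge of ring A is attached at Cb by ketone alkylation before nitrogen closes ring B, so that no strong base meets an imine beside two lactones.
- Compounds 1, 2, 5, 11, 17 and 39 are taken as commercial.

Step 1
Reactants: 1 (R)-4-benzyloxazolidin-2-one; 2 butanoyl chloride
Product: 4 (R)-4-benzyl-3-butanoyloxazolidin-2-one, via N-lithio oxazolidinone 3 (not isolated)
Conditions: n-BuLi, THF, −78 °C; then 2, −78 → 0 °C
Reagents that add atoms: none
Why: N-acylation of the lithiated oxazolidinone by the acid chloride is the standard loading of an Evans auxiliary and touches no stereocentre.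

Step 2
Reactants: 4 (R)-4-benzyl-3-butanoyloxazolidin-2-one; 5 3-(trimethylsilyl)prop-2-ynal
Product: 7 (R)-4-benzyl-3-[(2R,3R)-2-ethyl-3-hydroxy-5-(trimethylsilyl)pent-4-ynoyl]oxazolidin-2-one, via Z-boron enolate 6 (not isolated)
Conditions: Bu2BOTf, i-Pr2NEt, CH2Cl2, −78 → 0 °C; then 5, −78 → 0 °C; then pH 7 buffer, MeOH, H2O2, 0 °C
Reagents that add atoms: none
Why: Evans syn-aldol reaction, in which the Z-boron enolate adds through a closed chair transition state on the enolate face away from the benzyl group, so that the (R)-auxiliary sets both the ethyl centre Ca and the propargylic carbinol centre Ch as (2R,3R).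

Step 3
Reactants: 7 syn-aldol adduct
Product: 8 (R)-4-benzyl-3-[(2R,3R)-2-ethyl-3-(triisopropylsilyloxy)-5-(trimethylsilyl)pent-4-ynoyl]oxazolidin-2-one
Conditions: i-Pr3SiOTf, 2,6-lutidine, CH2Cl2, 0 °C
Reagents that add atoms: triisopropylsilyl triflate, CC(C)[Si](OS(=O)(=O)C(F)(F)F)(C(C)C)C(C)C
Why: Silylation of the secondary alcohol with a silyl triflate and a hindered base installs the bulky, acid-stable TIPS group that must survive the organolithium of step 6 and the acid of step 24.

Step 4
Reactants: 8 TIPS-protected aldol adduct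
Product: 9 (2S,3R)-2-ethyl-3-(triisopropylsilyloxy)-5-(trimethylsilyl)pent-4-yn-1-ol
Conditions: LiBH4, MeOH (1 equiv), THF, 0 °C
Reagents that add atoms: none
Why: Reductive cleavage of the N-acyl oxazolidinone by borohydride gives the primary alcohol (the future Cb) and returns the auxiliary without touching the two stereocentres.

Step 5
Reactants: 9 primary alcohol
Product: 10 (3R,4R)-4-(iodomethyl)-3-(triisopropylsilyloxy)-1-(trimethylsilyl)hex-1-yne
Conditions: I2, PPh3, imidazole, CH2Cl2, 0 °C → rt
Reagents that add atoms: iodine, II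
Why: Appel-type iodination of a primary alcohol through its alkoxyphosphonium salt proceeds by SN2 at the CH2 group and leaves the neighbouring stereocentres untouched.

Step 6
Reactants: 10 primary iodide; 11 N,N'-dimethoxy-N,N'-dimethyloxamide
Product: 13 (4S,5R)-4-ethyl-N-methoxy-N-methyl-2-oxo-5-(triisopropylsilyloxy)-7-(trimethylsilyl)hept-6-ynamide, via alkyllithium 12 (not isolated)
Conditions: t-BuLi (2.1 equiv), Et2O, −78 °C; then 11 (2 equiv), THF, −78 °C
Reagents that add atoms: none
Why: Lithium–iodine exchange followed by a Weinreb-type ketone synthesis, in which the chelated tetrahedral adduct at one amide group of the oxamide blocks a second addition, delivers the two-carbon 1,2-dicarbonyl unit (Cc and Cf) in one step.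

Step 7
Reactants: 13 α-keto Weinreb amide
Product: 14 2-[(2S,3R)-2-ethyl-3-(triisopropylsilyloxy)-5-(trimethylsilyl)pent-4-yn-1-yl]-N-methoxy-N-methyl-1,3-dioxolane-2-carboxamide
Conditions: (Me3SiOCH2)2, Me3SiOTf (cat.), CH2Cl2, −78 → 0 °C
Reagents that add atoms: 1,2-bis(trimethylsilyloxy)ethane, C[Si](C)(C)OCCO[Si](C)(C)C
Why: Silyl-triflate-catalysed ketalisation with the bis-silyl ether of ethylene glycol converts the only ketone (Cc) into its dioxolane under mild aprotic conditions, while the amide carbonyl cannot ketalise.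

Step 8
Reactants: 14 dioxolane Weinreb amide
Product: 16 1-{2-[(2S,3R)-2-ethyl-3-(triisopropylsilyloxy)pent-4-yn-1-yl]-1,3-dioxolan-2-yl}ethan-1-one, via TMS-alkynyl methyl ketone 15 (not isolated)
Conditions: MeMgBr, THF, 0 °C; then MeOH, K2CO3 (cat.), rt
Reagents that add atoms: methylmagnesium bromide, C[Mg]Br
Why: Weinreb ketone synthesis gives the methyl ketone (Cf=O with Ce as its methyl group) without over-addition, and methanolic carbonate then removes the alkynyl trimethylsilyl group by protodesilylation while the TIPS ether and the ketal stay.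

Step 9
Reactants: 17 (S)-5-(hydroxymethyl)dihydrofuran-2(3H)-one
Product: 18 (S)-5-[(tert-butyldiphenylsilyloxy)methyl]dihydrofuran-2(3H)-one
Conditions: t-BuPh2SiCl, imidazole, DMF, rt
Reagents that add atoms: tert-butyl(chloro)diphenylsilane, CC(C)(C)[Si](Cl)(c1ccccc1)c1ccccc1
Why: Standard silylation of the primary alcohol places a bulky group at C5 of the lactone, which will direct the two enolate steps that follow.

Step 10
Reactants: 18 silyl-protected lactone
Product: 20 (3R,5S)-5-[(tert-butyldiphenylsilyloxy)methyl]-3-methyldihydrofuran-2(3H)-one, via lithium enolate 19 (not isolated)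
Conditions: LiN(i-Pr)2, THF, −78 °C; then MeI, −78 °C
Reagents that add atoms: iodomethane, CI
Why: Lactone enolate alkylation, in which iodomethane approaches the face opposite the C5 silyloxymethyl group, should give the trans (3R,5S) lactone.

Step 11
Reactants: 20 trans-methyl lactone
Product: 22 (3S,5S)-5-[(tert-butyldiphenylsilyloxy)methyl]-3-methyldihydrofuran-2(3H)-one, via lithium enolate 21 (not isolated)
Conditions: LiN(i-Pr)2, THF, −78 °C; then 2,6-di-tert-butyl-4-methylphenol, −78 °C
Reagents that add atoms: none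
Why: Deprotonation and kinetic protonation, in which the bulky phenol delivers the proton to the enolate face opposite the C5 substituent, should turn the methyl group cis to it and give the (3S,5S) configuration of lactone E.

Step 12
Reactants: 22 cis-methyl lactone
Product: 23 (3S,5S)-5-(hydroxymethyl)-3-methyldihydrofuran-2(3H)-one
Conditions: Bu4NF, AcOH, THF, 0 °C → rt
Reagents that add atoms: none
Why: Fluoride-mediated desilylation, buffered with acetic acid so that the α-centre of the lactone is not epimerised.

Step 13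
Reactants: 23 hydroxymethyl lactone
Product: 24 (2S,4S)-4-methyl-5-oxotetrahydrofuran-2-carbaldehyde
Conditions: Dess–Martin periodinane, CH2Cl2, 0 °C → rt; used crude
Reagents that add atoms: none
Why: Dess–Martin oxidation gives the sensitive α-acyloxy aldehyde under non-basic conditions that do not epimerise the carbon next to the aldehyde.

Step 14
Reactants: 16 methyl ketone; 24 lactone E aldehyde
Product: 26 β-hydroxy ketone with (R)-carbinol at Cd, via lithium enolate 25 (not isolated)
Conditions: LiN(SiMe3)2, THF, −78 °C; then 24, −78 °C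
Reagents that add atoms: none
Why: Aldol addition of the lithium enolate of the methyl ketone, which can enolise only toward its methyl group, forms the Ce–Cd bond; polar Felkin–Anh attack anti to the ring C–O bond should favour the (R)-carbinol, and because this centre is re-set in steps 21 and 22 the minor epimer converges on the same material.

Step 15
Reactants: 26 aldol adduct
Product: 27 ynone precursor of the key step (O-TES ether of 26)
Conditions: Et3SiCl, imidazole, DMF, 0 °C
Reagents that add atoms: chlorotriethylsilane, CC[Si](Cl)(CC)CC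
Why: Mild silylation protects the β-hydroxy ketone against retro-aldol cleavage and elimination during the hot key step and leaves a silyl group that can later be removed in the presence of TIPS.

Step 16
Reactants: 27 ynone precursor
Product: 28 bicyclic butenolide (rings C and D) with quaternary Cf
Conditions: Mo(CO)6 (1.5 equiv), DMSO (10 equiv), toluene, 100 °C
Reagents that add atoms: molybdenum hexacarbonyl (gives one CO), [Mo].[C-]#[O+].[C-]#[O+].[C-]#[O+].[C-]#[O+].[C-]#[O+].[C-]#[O+]
Why: Mo(CO)6 loses CO under the action of DMSO and the zerovalent molybdenum binds the terminal alkyne and the ketone C=O, which couple oxidatively to an oxamolybdacyclopentene (new Cf–Cg bond); CO then inserts into the Mo–C(alkenyl) bond and C–O reductive elimination releases the butenolide. The closest known reaction type is the hetero-Pauson–Khand cyclocarbonylation of tethered ynals and ynones to fused butenolides, applied here to a dialkyl ketone that is activated inductively by the adjacent dioxolane carbon, a combination that is untested. Ring C closes in the oxidative coupling as the six-membered carbocycle of a 1,7-ynone (exo mode with respect to the metallacycle), and ring D closes by carbonyl insertion followed by acyl–oxygen bond formation at the former ketone oxygen. The one new stereocentre, the quaternary Cf, is controlled by the existing centres Ca and Ch: in the chair-like six-ring of the metallacycle the ethyl and OTIPS groups sit equatorial, which forces the Ce side chain axial on the ethyl face and should give the (R)-configured C–O carbon. The step needs chemoselectivity for the ketone over the lactone carbonyls and for six- over five-ring closure, which the inert lactones and the fully substituted, non-carbonyl Cc secure, and the terminal alkyne keeps allylic strain against the equatorial OTIPS group small.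

Step 17
Reactants: 28 bicyclic butenolide
Product: 30 α-bromobutenolide, via vicinal dibromide 29 (not isolated)
Conditions: Br2, CH2Cl2, 0 °C; then Et3N, 0 °C → rt
Reagents that add atoms: bromine, BrBr
Why: α-Bromination of an α,β-unsaturated lactone by bromine addition and base-induced loss of HBr removes the acidic α-hydrogen and so places bromine only at the α-carbon of lactone D.

Step 18
Reactants: 30 α-bromobutenolide
Product: 31 α-methylbutenolide
Conditions: Me4Sn, Pd2(dba)3 (cat.), AsPh3, CuI (cat.), NMP, 60 °C
Reagents that add atoms: tetramethylstannane, C[Sn](C)(C)C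
Why: Stille cross-coupling of the alkenyl bromide transfers a methyl group under neutral conditions that leave both lactones, the ketal and the silyl ethers intact.

Step 19
Reactants: 31 α-methylbutenolide
Product: 32 saturated cis-fused lactone D
Conditions: H2 (60 bar), 5% Rh/Al2O3, EtOAc, rt
Reagents that add atoms: none
Why: Heterogeneous hydrogenation should add both hydrogens syn from the face of the angular Ce methylene, which is the face opposite the allylic OTIPS group and the dioxolane, and thus set the cis ring fusion at Cg and the α-methyl centre of lactone D together.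

Step 20
Reactants: 32 saturated lactone with OTES at Cd
Product: 33 (R)-alcohol at Cd
Conditions: PPTS (cat.), MeOH, 0 °C → rt
Reagents that add atoms: none
Why: Acid-catalysed methanolysis cleaves the triethylsilyl ether selectively, since TES is far more labile than the hindered TIPS ether and the electron-poor dioxolane.

Step 21
Reactants: 33 (R)-alcohol
Product: 34 ketone at Cd
Conditions: Dess–Martin periodinane, CH2Cl2, 0 °C → rt; used without chromatography
Reagents that add atoms: none
Why: Dess–Martin oxidation erases the Cd carbinol centre under non-basic conditions, which matters because the resulting ketone is a β-acyloxy ketone that base could eliminate.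

Step 22
Reactants: 34 ketone at Cd
Product: 35 (S)-alcohol at Cd
Conditions: LiBH(s-Bu)3 (L-Selectride), THF, −78 °C
Reagents that add atoms: none
Why: Felkin–Anh-controlled hydride reduction, in which the bulky borohydride attacks anti to the ring C–O bond of lactone E, should give the (S)-carbinol (syn to the lactone oxygen) and leaves both lactones untouched at low temperature.

Step 23
Reactants: 35 (S)-alcohol
Product: 37 (R)-azide at Cd, via secondary triflate 36 (not isolated)
Conditions: Tf2O, pyridine, CH2Cl2, −40 °C; then Bu4NN3, MeCN, −40 → 0 °C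
Reagents that add atoms: tetrabutylammonium azide, CCCC[N+](CCCC)(CCCC)CCCC.[N-]=[N+]=[N-]
Why: SN2 displacement of the triflate by azide with inversion installs nitrogen at Cd in the (R)-configuration of the target, and a soluble azide at low temperature is used so that direct substitution outruns elimination and participation by a ketal oxygen.

Step 24
Reactants: 37 azido ketal
Product: 38 azido ketone (free Cc=O)
Conditions: CF3CO2H/H2O (9:1), CH2Cl2, 0 °C → rt
Reagents that add atoms: water, O
Why: Acid-catalysed ketal hydrolysis unmasks the Cc ketone, a strong acid being needed because the neighbouring acyloxy carbon retards oxocarbenium formation, while azide, lactones and the TIPS ether should tolerate it.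

Step 25
Reactants: 38 azido ketone; 39 1-chloro-4-iodobutane
Product: 41 ketone carrying a 4-chlorobutyl group at Cb, via lithium enolate 40 (not isolated)
Conditions: LiN(SiMe3)2 (1.05 equiv), THF, −78 °C; then 39 (3 equiv), DMPU, −78 → −20 °C
Reagents that add atoms: none
Why: Kinetic ketone enolate alkylation, possible only at Cb because Cf is quaternary and favoured over the less acidic lactones, attaches the four-carbon chain through its iodide end; the new Cb centre is of no consequence since Cb becomes sp2.

Step 26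
Reactants: 41 chlorobutyl azido ketone
Product: 45 O-TIPS ether of the target (pentacyclic enamine), via iminophosphorane 42 (not isolated), via chlorobutyl pyrroline 43 (not isolated), via azepinium chloride 44 (not isolated)
Conditions: PPh3 (1.05 equiv), toluene, rt → 100 °C; then NaI (cat.), i-Pr2NEt, MeCN, 80 °C
Reagents that add atoms: none
Why: Staudinger reaction and intramolecular aza-Wittig condensation close ring B as a five-membered cyclic imine without freeing an amine next to lactone E, after which iodide-catalysed intramolecular N-alkylation (7-exo-tet) closes ring A and loss of the Cb proton from the iminium ion gives the tetrasubstituted enamine.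

Step 27
Reactants: 45 O-TIPS ether of the target
Product: 46 CNP0154902.3 (target)
Conditions: HF·pyridine, pyridine, THF, 0 °C → rt; then aq. NaHCO3
Reagents that add atoms: none
Why: Fluoride-mediated cleavage of the TIPS ether under mildly acidic conditions frees the Ch hydroxyl without the base that could epimerise the lactones or move the acyl group of lactone D onto the cis hydroxyl.

Compound list
1 | (R)-4-benzyloxazolidin-2-one | O=C1N[C@H](Cc2ccccc2)CO1 | starting material
2 | butanoyl chloride | CCCC(Cl)=O | starting material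
3 | N-lithio oxazolidinone (lithium salt of 1, formed in situ) | O=C1N([Li])[C@H](Cc2ccccc2)CO1 | intermediate
4 | (R)-4-benzyl-3-butanoyloxazolidin-2-one | CCCC(=O)N1[C@H](Cc2ccccc2)COC1=O | intermediate
5 | 3-(trimethylsilyl)prop-2-ynal | C[Si](C)(C)C#CC=O | starting material
6 | Z-dibutylboron enolate of 4 (formed in situ) | CC/C=C(\OB(CCCC)CCCC)N1[C@H](Cc2ccccc2)COC1=O | intermediate
7 | (R)-4-benzyl-3-[(2R,3R)-2-ethyl-3-hydroxy-5-(trimethylsilyl)pent-4-ynoyl]oxazolidin-2-one | C[Si](C)(C)C#C[C@H](O)[C@@H](CC)C(=O)N1[C@H](Cc2ccccc2)COC1=O | intermediate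
8 | TIPS ether of 7 | C[Si](C)(C)C#C[C@H](O[Si](C(C)C)(C(C)C)C(C)C)[C@@H](CC)C(=O)N1[C@H](Cc2ccccc2)COC1=O | intermediate
9 | (2S,3R)-2-ethyl-3-(triisopropylsilyloxy)-5-(trimethylsilyl)pent-4-yn-1-ol | C[Si](C)(C)C#C[C@H](O[Si](C(C)C)(C(C)C)C(C)C)[C@@H](CC)CO | intermediate
10 | (3R,4R)-4-(iodomethyl)-3-(triisopropylsilyloxy)-1-(trimethylsilyl)hex-1-yne | C[Si](C)(C)C#C[C@H](O[Si](C(C)C)(C(C)C)C(C)C)[C@@H](CC)CI | intermediate
11 | N,N'-dimethoxy-N,N'-dimethyloxamide | CON(C)C(=O)C(=O)N(C)OC | starting material
12 | primary alkyllithium from 10 (formed in situ) | C[Si](C)(C)C#C[C@H](O[Si](C(C)C)(C(C)C)C(C)C)[C@@H](CC)C[Li] | intermediate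
13 | (4S,5R)-4-ethyl-N-methoxy-N-methyl-2-oxo-5-(triisopropylsilyloxy)-7-(trimethylsilyl)hept-6-ynamide | C[Si](C)(C)C#C[C@H](O[Si](C(C)C)(C(C)C)C(C)C)[C@@H](CC)CC(=O)C(=O)N(C)OC | intermediate
14 | 2-[(2S,3R)-2-ethyl-3-(triisopropylsilyloxy)-5-(trimethylsilyl)pent-4-yn-1-yl]-N-methoxy-N-methyl-1,3-dioxolane-2-carboxamide | C[Si](C)(C)C#C[C@H](O[Si](C(C)C)(C(C)C)C(C)C)[C@@H](CC)CC1(OCCO1)C(=O)N(C)OC | intermediate
15 | TMS-alkynyl methyl ketone (formed in situ) | C[Si](C)(C)C#C[C@H](O[Si](C(C)C)(C(C)C)C(C)C)[C@@H](CC)CC1(OCCO1)C(C)=O | intermediate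
16 | 1-{2-[(2S,3R)-2-ethyl-3-(triisopropylsilyloxy)pent-4-yn-1-yl]-1,3-dioxolan-2-yl}ethan-1-one | C#C[C@H](O[Si](C(C)C)(C(C)C)C(C)C)[C@@H](CC)CC1(OCCO1)C(C)=O | intermediate
17 | (S)-5-(hydroxymethyl)dihydrofuran-2(3H)-one | OC[C@@H]1CCC(=O)O1 | starting material
18 | (S)-5-[(tert-butyldiphenylsilyloxy)methyl]dihydrofuran-2(3H)-one | CC(C)(C)[Si](OC[C@@H]1CCC(=O)O1)(c1ccccc1)c1ccccc1 | intermediate
19 | lithium enolate of 18 (formed in situ) | CC(C)(C)[Si](OC[C@@H]1CC=C(O[Li])O1)(c1ccccc1)c1ccccc1 | intermediate
20 | (3R,5S)-5-[(tert-butyldiphenylsilyloxy)methyl]-3-methyldihydrofuran-2(3H)-one (trans) | CC(C)(C)[Si](OC[C@@H]1C[C@@H](C)C(=O)O1)(c1ccccc1)c1ccccc1 | intermediate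
21 | lithium enolate of 20 (formed in situ) | CC(C)(C)[Si](OC[C@@H]1CC(C)=C(O[Li])O1)(c1ccccc1)c1ccccc1 | intermediate
22 | (3S,5S)-5-[(tert-butyldiphenylsilyloxy)methyl]-3-methyldihydrofuran-2(3H)-one (cis) | CC(C)(C)[Si](OC[C@@H]1C[C@H](C)C(=O)O1)(c1ccccc1)c1ccccc1 | intermediate
23 | (3S,5S)-5-(hydroxymethyl)-3-methyldihydrofuran-2(3H)-one | OC[C@@H]1C[C@H](C)C(=O)O1 | intermediate
24 | (2S,4S)-4-methyl-5-oxotetrahydrofuran-2-carbaldehyde | O=C[C@@H]1C[C@H](C)C(=O)O1 | intermediate
25 | lithium enolate of 16 (formed in situ) | C#C[C@H](O[Si](C(C)C)(C(C)C)C(C)C)[C@@H](CC)CC1(OCCO1)C(=C)O[Li] | intermediate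
26 | aldol adduct: β-hydroxy ketone, (R)-carbinol at Cd, lactone E attached | C#C[C@H](O[Si](C(C)C)(C(C)C)C(C)C)[C@@H](CC)CC1(OCCO1)C(=O)C[C@@H](O)[C@@H]1C[C@H](C)C(=O)O1 | intermediate
27 | key-step precursor: ketal-protected α-dicarbonyl ynone with OTIPS (Ch), ethyl (Ca), OTES (Cd) and lactone E | C#C[C@H](O[Si](C(C)C)(C(C)C)C(C)C)[C@@H](CC)CC1(OCCO1)C(=O)C[C@@H](O[Si](CC)(CC)CC)[C@@H]1C[C@H](C)C(=O)O1 | intermediate
28 | key-step product: bicyclic butenolide (rings C and D), (R)-Cf, dioxolane at Cc, OTIPS at Ch, OTES side chain with lactone E | CC[C@H]1CC2(OCCO2)[C@]3(C[C@@H](O[Si](CC)(CC)CC)[C@@H]4C[C@H](C)C(=O)O4)OC(=O)C=C3[C@@H]1O[Si](C(C)C)(C(C)C)C(C)C | intermediate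
29 | vicinal dibromide of 28 (formed in situ; new centres undefined) | CC[C@H]1CC2(OCCO2)[C@]3(C[C@@H](O[Si](CC)(CC)CC)[C@@H]4C[C@H](C)C(=O)O4)OC(=O)C(Br)C3(Br)[C@@H]1O[Si](C(C)C)(C(C)C)C(C)C | intermediate
30 | α-bromobutenolide | CC[C@H]1CC2(OCCO2)[C@]3(C[C@@H](O[Si](CC)(CC)CC)[C@@H]4C[C@H](C)C(=O)O4)OC(=O)C(Br)=C3[C@@H]1O[Si](C(C)C)(C(C)C)C(C)C | intermediate
31 | α-methylbutenolide | CC[C@H]1CC2(OCCO2)[C@]3(C[C@@H](O[Si](CC)(CC)CC)[C@@H]4C[C@H](C)C(=O)O4)OC(=O)C(C)=C3[C@@H]1O[Si](C(C)C)(C(C)C)C(C)C | intermediate
32 | saturated cis-fused lactone D (Cg–H and α-H cis to Ce), OTES at Cd | CC[C@H]1CC2(OCCO2)[C@]3(C[C@@H](O[Si](CC)(CC)CC)[C@@H]4C[C@H](C)C(=O)O4)OC(=O)[C@H](C)[C@@H]3[C@@H]1O[Si](C(C)C)(C(C)C)C(C)C | intermediate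
33 | (R)-alcohol at Cd | CC[C@H]1CC2(OCCO2)[C@]3(C[C@@H](O)[C@@H]4C[C@H](C)C(=O)O4)OC(=O)[C@H](C)[C@@H]3[C@@H]1O[Si](C(C)C)(C(C)C)C(C)C | intermediate
34 | ketone at Cd | CC[C@H]1CC2(OCCO2)[C@]3(CC(=O)[C@@H]4C[C@H](C)C(=O)O4)OC(=O)[C@H](C)[C@@H]3[C@@H]1O[Si](C(C)C)(C(C)C)C(C)C | intermediate
35 | (S)-alcohol at Cd | CC[C@H]1CC2(OCCO2)[C@]3(C[C@H](O)[C@@H]4C[C@H](C)C(=O)O4)OC(=O)[C@H](C)[C@@H]3[C@@H]1O[Si](C(C)C)(C(C)C)C(C)C | intermediate
36 | (S)-triflate at Cd (formed in situ) | CC[C@H]1CC2(OCCO2)[C@]3(C[C@H](OS(=O)(=O)C(F)(F)F)[C@@H]4C[C@H](C)C(=O)O4)OC(=O)[C@H](C)[C@@H]3[C@@H]1O[Si](C(C)C)(C(C)C)C(C)C | intermediate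
37 | (R)-azide at Cd, ketal intact | CC[C@H]1CC2(OCCO2)[C@]3(C[C@@H](N=[N+]=[N-])[C@@H]4C[C@H](C)C(=O)O4)OC(=O)[C@H](C)[C@@H]3[C@@H]1O[Si](C(C)C)(C(C)C)C(C)C | intermediate
38 | azido ketone (free Cc=O) | CC[C@H]1CC(=O)[C@]3(C[C@@H](N=[N+]=[N-])[C@@H]4C[C@H](C)C(=O)O4)OC(=O)[C@H](C)[C@@H]3[C@@H]1O[Si](C(C)C)(C(C)C)C(C)C | intermediate
39 | 1-chloro-4-iodobutane | ClCCCCI | starting material
40 | lithium enolate of 38 (Cb=Cc, formed in situ) | CC[C@H]1C=C(O[Li])[C@]3(C[C@@H](N=[N+]=[N-])[C@@H]4C[C@H](C)C(=O)O4)OC(=O)[C@H](C)[C@@H]3[C@@H]1O[Si](C(C)C)(C(C)C)C(C)C | intermediate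
41 | azido ketone with 4-chlorobutyl at Cb (Cb configuration inconsequential, left undefined) | CC[C@H]1C(CCCCCl)C(=O)[C@]3(C[C@@H](N=[N+]=[N-])[C@@H]4C[C@H](C)C(=O)O4)OC(=O)[C@H](C)[C@@H]3[C@@H]1O[Si](C(C)C)(C(C)C)C(C)C | intermediate
42 | iminophosphorane at Cd (formed in situ) | CC[C@H]1C(CCCCCl)C(=O)[C@]3(C[C@@H](N=P(c5ccccc5)(c5ccccc5)c5ccccc5)[C@@H]4C[C@H](C)C(=O)O4)OC(=O)[C@H](C)[C@@H]3[C@@H]1O[Si](C(C)C)(C(C)C)C(C)C | intermediate
43 | ring B cyclic imine (1-pyrroline) with 4-chlorobutyl at Cb (formed in situ) | CC[C@H]1C(CCCCCl)C3=N[C@@H]([C@@H]2C[C@H](C)C(=O)O2)C[C@]32OC(=O)[C@H](C)[C@@H]2[C@@H]1O[Si](C(C)C)(C(C)C)C(C)C | intermediate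
44 | pentacyclic azepinium (iminium) chloride (formed in situ) | CC[C@H]1C2C3=[N+](CCCC2)[C@@H]([C@@H]2C[C@H](C)C(=O)O2)C[C@]32OC(=O)[C@H](C)[C@@H]2[C@@H]1O[Si](C(C)C)(C(C)C)C(C)C.[Cl-] | intermediate
45 | O-TIPS ether of the target (enamine Cb=Cc–N) | CC[C@H]1C2=C3N(CCCC2)[C@@H]([C@@H]2C[C@H](C)C(=O)O2)C[C@]32OC(=O)[C@H](C)[C@@H]2[C@@H]1O[Si](C(C)C)(C(C)C)C(C)C | intermediate
46 | CNP0154902.3 | CC[C@H]1C2=C3N(CCCC2)[C@@H]([C@@H]2C[C@H](C)C(=O)O2)C[C@]32OC(=O)[C@H](C)[C@@H]2[C@@H]1O | target

Total step count: 27 steps.
Longest linear sequence: 22 steps (steps 1–8 and 14–27, from 1). The lactone E aldehyde 24 is made in 5 steps (9–13) and joins in step 14.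

The three steps most likely to fail

1. Step 16 (key step). The oxidative coupling on molybdenum may not engage a hindered ketone that is activated only inductively, so that alkyne oligomerisation or thermal decomposition wins, or the ketone face may be chosen poorly. The fallback builds the same two rings stepwise by polar chemistry and sets out from 27. Palladium-catalysed oxidative methoxycarbonylation of the terminal alkyne (PdCl2 cat., CuCl2, NaOAc, CO, MeOH) would give the methyl ynoate F1. Anti-hydroiodination (NaI, AcOH) would give the (Z)-β-iodo enoate F2. An intramolecular Nozaki–Hiyama–Kishi addition of the alkenyl iodide to the ketone (CrCl2, NiCl2 cat., DMSO) would close ring C, and the tertiary alkoxide would lactonise onto the cis ester. This comes back to the route at 28.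

2. Step 25. C-alkylation by an unactivated primary iodide may be slower than proton exchange between the ketone enolate and the lactone α-positions (epimerisation) or than over-alkylation. The fallback uses an activated allylic electrophile and sets out from 38. The same enolate would be alkylated with (Z)-1,4-dichlorobut-2-ene to give the allylic chloride F4. The phosphine-mediated imine closure and iodide-catalysed N-alkylation of step 26, here an allylic displacement, would give the ring A-unsaturated enamine F5. Diimide reduction of the cis-disubstituted alkene (2-nitrobenzenesulfonyl hydrazide, Et3N), which should spare the tetrasubstituted enamine, comes back to the route at 45.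

3. Step 19. Hydrogen uptake at a tetrasubstituted alkene beside a quaternary carbon may be too slow, and face selectivity may erode under forcing conditions. The fallback uses hydroxyl-directed homogeneous hydrogenation and sets out from 31. The triethylsilyl ether would be cleaved first (PPTS, MeOH) to give the hydroxy butenolide F3. Its Cd hydroxyl sits on the Ce arm and can bind [Ir(cod)(PCy3)(py)]PF6 (H2, CH2Cl2), so that hydrogen is delivered to the Ce face. This comes back to the route at 33.

Further compounds
F1 | step 16 | methyl ynoate of 27 (methoxycarbonyl on the alkyne terminus) | COC(=O)C#C[C@H](O[Si](C(C)C)(C(C)C)C(C)C)[C@@H](CC)CC1(OCCO1)C(=O)C[C@@H](O[Si](CC)(CC)CC)[C@@H]1C[C@H](C)C(=O)O1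
F2 | step 16 | (Z)-β-iodo enoate of 27 | COC(=O)/C=C(\I)[C@H](O[Si](C(C)C)(C(C)C)C(C)C)[C@@H](CC)CC1(OCCO1)C(=O)C[C@@H](O[Si](CC)(CC)CC)[C@@H]1C[C@H](C)C(=O)O1
F3 | step 19 | α-methylbutenolide with free (R)-hydroxyl at Cd | CC[C@H]1CC2(OCCO2)[C@]3(C[C@@H](O)[C@@H]4C[C@H](C)C(=O)O4)OC(=O)C(C)=C3[C@@H]1O[Si](C(C)C)(C(C)C)C(C)C
F4 | step 25 | azido ketone with (Z)-4-chlorobut-2-enyl at Cb | CC[C@H]1C(C/C=C\CCl)C(=O)[C@]3(C[C@@H](N=[N+]=[N-])[C@@H]4C[C@H](C)C(=O)O4)OC(=O)[C@H](C)[C@@H]3[C@@H]1O[Si](C(C)C)(C(C)C)C(C)C
F5 | step 25 | O-TIPS enamine with a cis double bond in ring A | CC[C@H]1C2=C3N(C/C=C\C2)[C@@H]([C@@H]2C[C@H](C)C(=O)O2)C[C@]32OC(=O)[C@H](C)[C@@H]2[C@@H]1O[Si](C(C)C)(C(C)C)C(C)C
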